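In a one-step world, where first end groups meet second end groups and nothing else happens, a slow feed of either one merely delays the links. Thursday's run says otherwise: from 20.0 min the links stand near 32.5%, yet first end groups fall from 38.2% to 13.5%. So I take it that second end groups are lost on a clock of their own.

the same everywhere: second end groups 0.525 M
- Thursday's: first end groups 0.50 M; third end groups 0.25 M; run made earlier
- Wednesday's: first end groups 0.50 M; third end groups 0.17 M; run made earlier
- Saturday's: first end groups 0.50 M; third end groups 0.38 M; run made earlier
- noon: first end groups 0.50 M (fed, over 40 min); third end groups 0.250 M; all else is in the flask from the start; the feed brings no volume worth counting; time 1.5 h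
- summer: first end groups 0.50 M; third end groups 0.250 M (fed, over 40 min); all else is in the flask from the start; the feed brings no volume worth counting; time 1.5 h
- autumn: first end groups 0.50 M; third end groups 0.250 M; everything together at the start; time 1.5 h

| run | time / min | links / % | first end groups / % |
|---|---|---|---|
| Thursday's | 6.00 | 21.0 | 64.1 |
| Thursday's | 20.0 | 32.2 | 38.2 |
| Thursday's | 30.0 | 32.7 | 31.0 |
| Thursday's | 50.0 | 32.4 | 21.4 |
| Thursday's | 60.0 | 32.6 | 17.6 |
| Thursday's | 90.0 | 32.4 | 13.5 |
| Wednesday's | 10.0 | 29.1 | 51.2 |
| Wednesday's | 20.0 | 33.4 | 37.5 |
| Wednesday's | 25.0 | 33.6 | 33.1 |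
| Wednesday's | 40.0 | 33.1 | 23.0 |
| Wednesday's | 50.0 | 33.9 | 17.2 |
| Saturday's | 4.00 | 18.0 | 73.4 |
| Saturday's | 8.00 | 25.0 | 60.4 |
| Saturday's | 12.0 | 29.6 | 51.5 |
| Saturday's | 20.0 | 29.0 | 38.3 |
| Saturday's | 30.0 | 30.6 | 29.4 |
| Saturday's | 50.0 | 31.1 | 20.1 |

(readings scatter by 1 percentage point)

- the flask with the highest amount of links, in percent of the first end groups charged ("all alike" if they lie within 1.5 percentage points) (noon / summer / autumn / all alike)
- final links, as a percentage of the first end groups charged, in noon
- final links, as a percentage of the first end groups charged, in summer
- final links, as a percentage of the first end groups charged, in autumn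

- the numbers in the tables scatter with a standard deviation of 1 percentage point

Thursday's links reach 21.0% at 6.00 min. Read as a first-order rise to the plateau, this gives second end groups a mean life of

τ = 5.76 min.

The links take a fraction s = 30.9% of their charge, so their pseudo-first-order life with the first end groups' share removed is

τ₀ = τ/(1 − s) = 8.34 min.

Dividing by the feed time 40 min gives

f = 0.209.

This feed share is the fraction of a slowly fed charge that goes in during one such life.

For noon, adding up links along the rising feed gives

plateau × f/(1 − s) = 9.80%.

Autumn repeats Thursday, so I take 32.5%. For summer, f isn't enough. I also need the plateaus of Wednesday, 33.5%, and Saturday, 30.2%. As a rough guess I set summer's third end groups at f of their charge on that slope, which gives 35.5%. So I expect summer highest.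

The forecast says all alike, with 32%, 32.8% and 32.4% for noon, summer and autumn, because “the flask still ends on the flat maximum”.

The simulation puts summer highest: noon 9.99%, summer 36.7%, autumn 32.5%.

    first end groups + second end groups → links (k = 0.150 L mol⁻¹ min⁻¹)
    second end groups + third end groups → links of the second sort (k = 0.330 L mol⁻¹ min⁻¹)
    first end groups ⇌ dormant form (K = 5.40, k = 0.0280 min⁻¹)
    second end groups → decomposed reagent (k = 0.0820 min⁻¹)
    2 third end groups → self-condensation product (k = 0.490 L mol⁻¹ min⁻¹)

A neighbour of noon holds 0.21 M of second end groups, 0.420 equiv. Taking their life as unchanged, f stays 0.209, and links scale with the second end groups charged, so I reckon 3.92%. That flask ends with 23.6% of its first end groups left and links at 3.92%.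

(Readings and results were computed with constants of no real substance; the scatter is artificial.)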